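The runs are calculated for an exercise; scatter was added.

Temperature shifts how starting material divides between target and quenched substrate, and I want that division for the asked flasks.

| flask | starting material | protic impurity | free enzyme | temperature | remark | time |
|---|---|---|---|---|---|---|
| ochre | 0.090 M | 0.18 M | 74 µM | −2 °C | run made earlier |  |
| violet | 0.36 M | 0.18 M | 74 µM | 36 °C | run made earlier |  |
| teal | 0.18 M | 0.18 M | 37 µM | −2 °C | run made earlier |  |
| Friday's | 0.18 M | 0.180 M | 74 µM | 40 °C |  | 5.0 h |
| Sunday's | 0.18 M | 0.180 M | 74 µM | 50 °C |  | 5.0 h |
| Wednesday's | 0.18 M | 0.180 M | 74 µM | 5 °C |  | 5.0 h |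
| Monday's | 0.18 M | 0.180 M | 74 µM | 20 °C |  | 5.0 h |
| Tuesday's | 0.18 M | 0.180 M | 74 µM | −20 °C |  | 5.0 h |

ochre run (percent of the starting material charged)

| time / h | target / % | starting material / % |
|---|---|---|
| 1.00 | 57.3 | 36.2 |
| 2.00 | 78.3 | 12.0 |
| 3.00 | 85.5 | 4.0 |
| 6.00 | 88.7 | 0.1 |
| 12.0 | 89.1 | 0 |

violet run (percent of the starting material charged)

| time / min | target / % | starting material / % |
|---|---|---|
| 25.0 | 74.3 | 3.3 |
| 40.0 | 75.5 | 1.3 |
| 60.0 | 75.8 | 1.0 |
| 80.0 | 76.1 | 0.1 |
| 120 | 75.9 | 0 |

teal run (percent of the starting material charged)

| time / h | target / % | starting material / % |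
|---|---|---|
| 1.00 | 30.6 | 59.6 |
| 2.00 | 51.1 | 34.8 |
| 3.00 | 63.8 | 20.2 |
| 6.00 | 77.4 | 3.7 |
| 12.0 | 79.8 | 0 |

(each reading ± 0.3 percentage points)

- the flasks put in order of amount of target, in percent of the starting material charged, best first, at 5.0 h (Friday's / Sunday's / Wednesday's / Monday's / Tuesday's)
- the same order at 40 h (Friday's / Sunday's / Wednesday's / Monday's / Tuesday's)
- the amount of target, in percent of the starting material charged of the flask you put first, at 5.0 h
- the amount of target, in percent of the starting material charged of the flask you put last, at 5.0 h

- steps thought possible: free enzyme -> unfolded enzyme; starting material + free enzyme -> target + free enzyme; starting material + protic impurity -> quenched substrate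

I call S, the selectivity factor, the ratio of target to quenched substrate once starting material has gone, and I count as quenched what target lacks of the charge. Ochre ends at 89.1% target, so S is 8.17, and that is my first guess for Wednesday's. But ochre has half of Wednesday's charge. Teal has Wednesday's charge and half the enzyme, and it ends at S of 3.95. Target forms on enzyme and the quench runs on impurity, so I expect S to scale as enzyme over impurity. Scaled to full enzyme, teal gives S_C = 7.90, my cold selectivity factor, which is 0.967 of ochre's value, so the charge costs little between these runs.

But both runs stand at −2 °C, and Wednesday's stands at 5 °C. Violet, at 36 °C, ends at S of 3.15, lower, but violet differs from teal in charge as well as temperature, and it may have lost enzyme, so I draw no slope from it. I carry S_C to Wednesday's with that doubt, which means 88.8% target. If warmth is what lowers violet, that estimate for Wednesday's stands high.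

Does Wednesday's finish? Its charge stands at 2430 turnovers per enzyme. Ochre's starting material falls to 36.2% in 1.00 h, a pseudo-first-order constant of 1.02 /h. Held for 5.0 h, that leaves 0.622%, though Wednesday's has twice ochre's charge, so this is an estimate. S_C supposes living enzyme, though, and Sunday's at 50 °C stands hotter than any run, so I put no number on it.

The forecast gives Wednesday's > Monday's > Friday's > Tuesday's > Sunday's at 5.0 h and Tuesday's > Wednesday's > Monday's > Friday's > Sunday's at 40 h, with 87% first and 42% last. Of Sunday's it says “enzyme dies within minutes, quench takes the rest”.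

The flask gives Wednesday's > Monday's > Tuesday's > Friday's > Sunday's at 5.0 h and Tuesday's > Wednesday's > Monday's > Friday's > Sunday's at 40 h. Wednesday's holds 87.2%. Sunday's holds 6.50%, which is 36 percentage points under the forecast, with free enzyme at 0% and quenched substrate at 91.3% by 2.50 h. Wednesday's S is 6.81, below my S_C of 7.90, and Sunday's, left ten times as long, is 0.0695.

    free enzyme → unfolded enzyme (k = 2.50 × 10⁻⁶ /s, Ea = 275 kJ/mol)
    starting material + free enzyme → target + free enzyme, rate k2*[starting material]*[free enzyme]/(1 + ([starting material]/Km2)) (0.550 M, k = 18.0 /M/s, Ea = 47.0 kJ/mol)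
    starting material + protic impurity → quenched substrate (k = 0.00130 /M/s, Ea = 59.0 kJ/mol)
    (constants at 20 °C)

Take Wednesday's with 0.31 M of impurity: S_C scaled by impurity gives 4.59, so 82.1% target. The computed flask gives 79.8%.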